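**Plan**

- Numbering: decalin C1–C10 (ring A = C1–C5, C10; ring B = C5–C10); C11 = benzylic CH2 on C9; methyls on C4, C5, C8, C9.
- Retrosynthetic cuts: oxazole C2 (orthoacetate) and aryl C–N (nitration); C11–aryl (aryllithium + C11 aldehyde, then removal of the C11 oxygen); C4–CH3 (cuprate) and the C2 oxygen; C9–C10; ring A (α-methyl aldehyde at C5 + methyl vinyl ketone); C9=CH2 (formaldehyde).
- Enabling feature: the C9 methyl is an exocyclic CH2 plus one hydrogen atom, and C10 is the β-carbon of a ring-A enone once C2 is a carbonyl. Ring B can therefore close by adding a tertiary C9 radical to one arm of a 4-methyl-4-alkylcyclohexadienone whose sp3 carbon is C5.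
- Forward order: citronellal chain (C6–C9, C11) → ring A (Robinson annulation, dehydrogenation) → ring B (radical closure) → C4 methyl and C2 deoxygenation → arene on C11 → oxazole ring last.
- Stereochemistry: C8 is the stereocentre of (S)-citronellal; C5, C9 and C10 are all set in the ring-B closure under its control (chair transition state, tether-enforced cis fusion); no later step touches them.

Key step: step 11

Remark: 4-methoxybenzene-1,3-diol is taken as a purchasable arene; TBS = tert-butyldimethylsilyl, TBSO = tert-butyldimethylsilyloxy, MOM = methoxymethyl, Tr = triphenylmethyl.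

**Route**

Step 1
Reactants: 1 (S)-citronellal [(3S)-3,7-dimethyloct-6-enal]; 2 formaldehyde (37% aqueous)
Product: 3 (3S)-3,7-dimethyl-2-methylideneoct-6-enal
Conditions: pyrrolidine (10 mol%), propionic acid (10 mol%), i-PrOH, 45 °C
Reagents that add atoms: none
Why: Amine-catalysed Mannich-type α-methylenation of the aldehyde installs the future C9 methylene; the stereocentre (future C8) is β to the carbonyl and is not involved.

Step 2
Reactants: 3 (3S)-3,7-dimethyl-2-methylideneoct-6-enal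
Product: 4 (3S)-3,7-dimethyl-2-methylideneoct-6-en-1-ol
Conditions: NaBH4, CeCl3·7H2O, MeOH, 0 °C
Reagents that add atoms: none
Why: Luche 1,2-reduction of the enal should give the allylic alcohol without conjugate reduction.

Step 3
Reactants: 4 (3S)-3,7-dimethyl-2-methylideneoct-6-en-1-ol
Product: 5 tert-butyl{[(3S)-3,7-dimethyl-2-methylideneoct-6-en-1-yl]oxy}dimethylsilane
Conditions: TBSCl, imidazole, CH2Cl2, rt
Reagents that add atoms: tert-butyldimethylsilyl chloride, CC(C)(C)[Si](C)(C)Cl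
Why: Standard silylation of a primary alcohol gives an ether that tolerates the base, hydride, oxidant and radical steps up to step 12.

Step 4
Reactants: 5 tert-butyl{[(3S)-3,7-dimethyl-2-methylideneoct-6-en-1-yl]oxy}dimethylsilane
Product: 7 (4S)-4-methyl-5-[(TBSO)methyl]hex-5-enal, via epoxide 2,2-dimethyl-3-{(3S)-3-methyl-4-[(TBSO)methyl]pent-4-en-1-yl}oxirane 6 (not isolated)
Conditions: mCPBA (1.05 equiv), CH2Cl2, −10 → 0 °C; then H5IO6, THF/H2O, 0 °C
Reagents that add atoms: mCPBA, OOC(=O)c1cccc(Cl)c1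
Why: Prilezhaev epoxidation is much faster at the electron-rich trisubstituted alkene than at the 1,1-disubstituted alkene deactivated by its allylic silyloxy group, and periodic acid cleaves the epoxide (via the diol) to the aldehyde and acetone; the epoxide stereocentre is irrelevant.

Step 5
Reactants: 7 (4S)-4-methyl-5-[(TBSO)methyl]hex-5-enal
Product: 8 (5S)-5-methyl-6-[(TBSO)methyl]hept-6-en-2-ol (C2 epimers)
Conditions: MeMgBr, THF, −78 → 0 °C
Reagents that add atoms: methylmagnesium bromide, C[Mg]Br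
Why: Grignard addition to the aldehyde supplies the future 5-methyl group; the carbinol centre forms unselectively and is oxidised away in step 6.

Step 6
Reactants: 8 (5S)-5-methyl-6-[(TBSO)methyl]hept-6-en-2-ol
Product: 9 (5S)-5-methyl-6-[(TBSO)methyl]hept-6-en-2-one
Conditions: Dess–Martin periodinane, CH2Cl2, 0 °C → rt
Reagents that add atoms: none
Why: Dess–Martin oxidation of a secondary alcohol to the methyl ketone leaves the alkene and silyl ether untouched.

Step 7
Reactants: 9 (5S)-5-methyl-6-[(TBSO)methyl]hept-6-en-2-one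
Product: 10 (5S)-2,5-dimethyl-6-[(TBSO)methyl]hept-6-enenitrile (C2 epimers)
Conditions: TosMIC, t-BuOK, EtOH (2 equiv), DME, 0 → 35 °C
Reagents that add atoms: p-toluenesulfonylmethyl isocyanide, Cc1ccc(cc1)S(=O)(=O)C[N+]#[C-]
Why: Van Leusen reductive cyanation converts the ketone into the one-carbon-longer nitrile under purely basic conditions; the new centre forms unselectively and later becomes the non-stereogenic C5 of the dienone.

Step 8
Reactants: 10 (5S)-2,5-dimethyl-6-[(TBSO)methyl]hept-6-enenitrile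
Product: 11 (5S)-2,5-dimethyl-6-[(TBSO)methyl]hept-6-enal (C2 epimers)
Conditions: DIBAL-H, CH2Cl2, −78 °C; aqueous Rochelle salt
Reagents that add atoms: water, O
Why: DIBAL half-reduction of the nitrile to the N-aluminoimine and hydrolysis should give the α-methyl aldehyde needed for the annulation.

Step 9
Reactants: 11 (5S)-2,5-dimethyl-6-[(TBSO)methyl]hept-6-enal; 12 methyl vinyl ketone
Product: 15 4-methyl-4-{(3S)-3-methyl-4-[(TBSO)methyl]pent-4-en-1-yl}cyclohex-2-en-1-one (C4 epimers), via Michael adduct (5S)-2,5-dimethyl-2-(3-oxobutyl)-6-[(TBSO)methyl]hept-6-enal 13 (not isolated), via ketol 3-hydroxy-4-methyl-4-{(3S)-3-methyl-4-[(TBSO)methyl]pent-4-en-1-yl}cyclohexan-1-one 14 (not isolated)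
Conditions: KOH (0.2 equiv), EtOH, 0 → 60 °C
Reagents that add atoms: none
Why: Robinson annulation: Michael addition of the α-branched aldehyde enolate to the vinyl ketone creates the quaternary carbon (future C5) and aldol condensation closes ring A; the quaternary centre forms unselectively, which is harmless because it is non-stereogenic in 17.

Step 10
Reactants: 15 4-methyl-4-{(3S)-3-methyl-4-[(TBSO)methyl]pent-4-en-1-yl}cyclohex-2-en-1-one
Product: 17 4-methyl-4-{(3S)-3-methyl-4-[(TBSO)methyl]pent-4-en-1-yl}cyclohexa-2,5-dien-1-one, via silyl dienol ether trimethyl[(4-methyl-4-{(3S)-3-methyl-4-[(TBSO)methyl]pent-4-en-1-yl}cyclohexa-1,5-dien-1-yl)oxy]silane 16 (not isolated)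
Conditions: TMSCl, LDA (internal quench), THF, −78 °C; solvent switch; Pd(OAc)2 (1.05 equiv), MeCN, rt
Reagents that add atoms: none
Why: Saegusa–Ito dehydrogenation: kinetic α′-deprotonation gives the cross-conjugated silyl dienol ether and Pd(II) introduces the second ring alkene, so the two enone arms become constitutionally equivalent and the quaternary carbon is no longer a stereocentre.

Step 11
Reactants: 17 4-methyl-4-{(3S)-3-methyl-4-[(TBSO)methyl]pent-4-en-1-yl}cyclohexa-2,5-dien-1-one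
Product: 18 (4aS,7S,8R,8aR)-4a,7,8-trimethyl-8-[(TBSO)methyl]-4a,5,6,7,8,8a-hexahydronaphthalen-2(1H)-one (cis-fused; decalin descriptors 5S,8S,9R,10R)
Conditions: Fe(acac)3 (0.3 equiv), PhSiH3 (2.5 equiv), EtOH/ethylene glycol 5:1, 0.02 M, 60 °C
Reagents that add atoms: none
Why: An iron hydride formed from Fe(acac)3 and PhSiH3 transfers a hydrogen atom to the terminal CH2 of the 1,1-disubstituted alkene, creating the C9 methyl and a nucleophilic tertiary C9 radical that adds to the enone β-carbon C10; the α-keto radical is then reduced to the enolate and protonated at C1 by ethanol. The closest known reaction type is the iron-hydride HAT-initiated reductive alkene–enone coupling (radical conjugate addition) that forms quaternary centres, here run intramolecularly. Ring B (C5–C10) closes 6-exo-trig through a chair transition state. C10: the tether from C5 reaches only the dienone face on which it sits, so C9–C10 forms syn to C5–C6 and the fusion is cis; C5: the two enone arms are diastereotopic and the chair with the C8 methyl equatorial uses the arm that places 5-CH3 trans to 8-CH3; C9: in that chair the small new methyl takes the axial site next to the spectator arm and the CH2OTBS group the equatorial one. The step needs hydrogen-atom transfer to the electron-neutral alkene and not to the electron-poor dienone (polarity: the dienone is a poor HAT acceptor but a good radical acceptor), ring closure faster than reduction of the radical (6-exo geometry, high dilution) and arm/face selection (C8 stereocentre from citronellal); the surviving enone is the handle for C4 and C3=C4.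

Step 12
Reactants: 18 (4aS,7S,8R,8aR)-4a,7,8-trimethyl-8-[(TBSO)methyl]-4a,5,6,7,8,8a-hexahydronaphthalen-2(1H)-one
Product: 20 (4aR,7S,8R,8aR)-4,4a,7,8-tetramethyl-8-[(TBSO)methyl]-4a,5,6,7,8,8a-hexahydronaphthalen-2(1H)-one, via silyl enol ether trimethyl({(4aS,7S,8R,8aR)-4,4a,7,8-tetramethyl-8-[(TBSO)methyl]-1,4,4a,5,6,7,8,8a-octahydronaphthalen-2-yl}oxy)silane (C4 epimer not assigned) 19 (not isolated)
Conditions: Me2CuLi (from MeLi, CuI), TMSCl, THF, −78 → −30 °C; solvent switch; Pd(OAc)2, MeCN, rt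
Reagents that add atoms: lithium dimethylcuprate, [Li+].C[Cu-]C
Why: TMSCl-accelerated cuprate conjugate addition places the methyl on C4 and traps the enolate regiospecifically as the C2–C3 silyl enol ether, and Saegusa–Ito oxidation restores the C3=C4 alkene, erasing the transient C4 stereocentre.

Step 13
Reactants: 20 (4aR,7S,8R,8aR)-4,4a,7,8-tetramethyl-8-[(TBSO)methyl]-4a,5,6,7,8,8a-hexahydronaphthalen-2(1H)-one
Product: 22 [(4'aR,7'S,8'R,8'aR)-4',4'a,7',8'-tetramethyl-4'a,5',6',7',8',8'a-hexahydro-1'H-spiro[1,3-dithiolane-2,2'-naphthalen]-8'-yl]methanol, via silyl ether tert-butyldimethyl{[(4'aR,7'S,8'R,8'aR)-4',4'a,7',8'-tetramethyl-4'a,5',6',7',8',8'a-hexahydro-1'H-spiro[1,3-dithiolane-2,2'-naphthalen]-8'-yl]methoxy}silane 21 (not isolated)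
Conditions: HS(CH2)2SH, BF3·OEt2, CH2Cl2, 0 °C → rt; then MeOH, rt
Reagents that add atoms: ethane-1,2-dithiol, SCCS
Why: Lewis-acid dithioketalisation of the enone keeps the alkene at C3=C4 (as with steroidal Δ4-3-ketones), and acid methanolysis in the same flask removes the silyl ether, which is no longer needed.

Step 14
Reactants: 22 [(4'aR,7'S,8'R,8'aR)-4',4'a,7',8'-tetramethyl-4'a,5',6',7',8',8'a-hexahydro-1'H-spiro[1,3-dithiolane-2,2'-naphthalen]-8'-yl]methanol
Product: 23 [(1R,2S,4aR,8aR)-1,2,4a,5-tetramethyl-1,2,3,4,4a,7,8,8a-octahydronaphthalen-1-yl]methanol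
Conditions: Raney Ni (W-2, acetone-deactivated), EtOH, reflux
Reagents that add atoms: none
Why: Mozingo desulfurisation replaces both C–S bonds at C2 by C–H and should leave the hindered trisubstituted C3=C4 alkene in place, as in the classical conversion of Δ4-3-ketone thioketals into Δ4-alkenes.

Step 15
Reactants: 23 [(1R,2S,4aR,8aR)-1,2,4a,5-tetramethyl-1,2,3,4,4a,7,8,8a-octahydronaphthalen-1-yl]methanol
Product: 24 (1R,2S,4aR,8aR)-1,2,4a,5-tetramethyl-1,2,3,4,4a,7,8,8a-octahydronaphthalene-1-carbaldehyde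
Conditions: Dess–Martin periodinane, CH2Cl2, 0 °C → rt
Reagents that add atoms: none
Why: Dess–Martin oxidation of the neopentyl alcohol gives an aldehyde with no α-hydrogen, so C9 cannot epimerise.

Step 16
Reactants: 25 4-methoxybenzene-1,3-diol
Product: 26 1-methoxy-2,4-bis(methoxymethoxy)benzene
Conditions: MOMCl, i-Pr2NEt, CH2Cl2, 0 °C → rt
Reagents that add atoms: chloromethyl methyl ether, COCCl
Why: O-alkylation of both phenols gives two strong ortho-directing groups that are stable to organolithiums and radicals and come off with mild acid at the end.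

Step 17
Reactants: 26 1-methoxy-2,4-bis(methoxymethoxy)benzene; 24 (1R,2S,4aR,8aR)-1,2,4a,5-tetramethyl-1,2,3,4,4a,7,8,8a-octahydronaphthalene-1-carbaldehyde
Product: 28 [3-methoxy-2,6-bis(methoxymethoxy)phenyl][(1R,2S,4aR,8aR)-1,2,4a,5-tetramethyl-1,2,3,4,4a,7,8,8a-octahydronaphthalen-1-yl]methanol (carbinol epimers), via aryllithium [3-methoxy-2,6-bis(methoxymethoxy)phenyl]lithium 27 (not isolated)
Conditions: 26, n-BuLi, TMEDA, THF, 0 °C; then 24, −78 → 0 °C; aq. NH4Cl
Reagents that add atoms: none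
Why: Directed ortho-metalation occurs at the position flanked by both OMOM groups and the aryllithium adds to the non-enolisable neopentyl aldehyde; the carbinol centre forms unselectively and is removed in steps 18–19.

Step 18
Reactants: 28 [3-methoxy-2,6-bis(methoxymethoxy)phenyl][(1R,2S,4aR,8aR)-1,2,4a,5-tetramethyl-1,2,3,4,4a,7,8,8a-octahydronaphthalen-1-yl]methanol
Product: 30 O-{[3-methoxy-2,6-bis(methoxymethoxy)phenyl][(1R,2S,4aR,8aR)-1,2,4a,5-tetramethyl-1,2,3,4,4a,7,8,8a-octahydronaphthalen-1-yl]methyl} S-methyl carbonodithioate, via sodium O-{[3-methoxy-2,6-bis(methoxymethoxy)phenyl][(1R,2S,4aR,8aR)-1,2,4a,5-tetramethyl-1,2,3,4,4a,7,8,8a-octahydronaphthalen-1-yl]methyl} carbonodithioate 29 (not isolated)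
Conditions: NaHMDS, CS2, THF, −78 → 0 °C; then MeI
Reagents that add atoms: carbon disulfide, S=C=S; iodomethane, CI
Why: Xanthate formation (first half of the Barton–McCombie deoxygenation) from the sodium alkoxide, which has no β-hydrogen and so cannot undergo Chugaev elimination later.

Step 19
Reactants: 30 O-{[3-methoxy-2,6-bis(methoxymethoxy)phenyl][(1R,2S,4aR,8aR)-1,2,4a,5-tetramethyl-1,2,3,4,4a,7,8,8a-octahydronaphthalen-1-yl]methyl} S-methyl carbonodithioate
Product: 31 1-methoxy-2,4-bis(methoxymethoxy)-3-{[(1R,2S,4aR,8aS)-1,2,4a,5-tetramethyl-1,2,3,4,4a,7,8,8a-octahydronaphthalen-1-yl]methyl}benzene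
Conditions: n-Bu3SnH, AIBN, toluene, 100 °C
Reagents that add atoms: none
Why: Barton–McCombie radical deoxygenation passes through a stabilised benzylic C11 radical, so no cation is formed that could trigger Wagner–Meerwein shifts at the neopentyl centre or touch the alkene.

Step 20
Reactants: 31 1-methoxy-2,4-bis(methoxymethoxy)-3-{[(1R,2S,4aR,8aS)-1,2,4a,5-tetramethyl-1,2,3,4,4a,7,8,8a-octahydronaphthalen-1-yl]methyl}benzene
Product: 32 1-methoxy-2,4-bis(methoxymethoxy)-5-nitro-3-{[(1R,2S,4aR,8aS)-1,2,4a,5-tetramethyl-1,2,3,4,4a,7,8,8a-octahydronaphthalen-1-yl]methyl}benzene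
Conditions: HNO3 (65%, 1.05 equiv), AcOH/CH2Cl2, −15 °C
Reagents that add atoms: nitric acid, O[N+](=O)[O-]
Why: Electrophilic aromatic nitration should go to the one free position that is ortho to one OMOM and para to the other, and the very electron-rich arene should react at low temperature before the trisubstituted alkene does.

Step 21
Reactants: 32 1-methoxy-2,4-bis(methoxymethoxy)-5-nitro-3-{[(1R,2S,4aR,8aS)-1,2,4a,5-tetramethyl-1,2,3,4,4a,7,8,8a-octahydronaphthalen-1-yl]methyl}benzene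
Product: 33 5-methoxy-2,4-bis(methoxymethoxy)-3-{[(1R,2S,4aR,8aS)-1,2,4a,5-tetramethyl-1,2,3,4,4a,7,8,8a-octahydronaphthalen-1-yl]methyl}aniline
Conditions: Fe powder, NH4Cl, EtOH/H2O, 70 °C
Reagents that add atoms: none
Why: Béchamp-type iron reduction of the nitro group is near-neutral, so the MOM ethers stay on and the alkene is not reduced.

Step 22
Reactants: 33 5-methoxy-2,4-bis(methoxymethoxy)-3-{[(1R,2S,4aR,8aS)-1,2,4a,5-tetramethyl-1,2,3,4,4a,7,8,8a-octahydronaphthalen-1-yl]methyl}aniline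
Product: 35 5-methoxy-2-methyl-7-{[(1R,2S,4aR,8aS)-1,2,4a,5-tetramethyl-1,2,3,4,4a,7,8,8a-octahydronaphthalen-1-yl]methyl}-1,3-benzoxazol-6-ol, via 4-amino-6-methoxy-2-{[(1R,2S,4aR,8aS)-1,2,4a,5-tetramethyl-1,2,3,4,4a,7,8,8a-octahydronaphthalen-1-yl]methyl}benzene-1,3-diol hydrochloride 34 (not isolated)
Conditions: HCl (1.25 M in MeOH), 40 °C; evaporate under argon; MeC(OEt)3, EtOH, 80 °C
Reagents that add atoms: triethyl orthoacetate, CCOC(C)(OCC)OCC
Why: Acid methanolysis removes both MOM groups and the o-aminophenol salt condenses with the orthoester (imidate formation, cyclisation, loss of ethanol) to the 2-methylbenzoxazole; only the hydroxyl ortho to nitrogen can cyclise, so the other phenol stays free.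

**Compound list**

1 | (S)-citronellal, (3S)-3,7-dimethyloct-6-enal | C[C@@H](CCC=C(C)C)CC=O | starting material
2 | formaldehyde | C=O | starting material
3 | (3S)-3,7-dimethyl-2-methylideneoct-6-enal | C=C(C=O)[C@@H](C)CCC=C(C)C | intermediate
4 | (3S)-3,7-dimethyl-2-methylideneoct-6-en-1-ol | OCC(=C)[C@@H](C)CCC=C(C)C | intermediate
5 | tert-butyl{[(3S)-3,7-dimethyl-2-methylideneoct-6-en-1-yl]oxy}dimethylsilane | CC(C)(C)[Si](C)(C)OCC(=C)[C@@H](C)CCC=C(C)C | intermediate
6 | 2,2-dimethyl-3-{(3S)-3-methyl-4-[(TBSO)methyl]pent-4-en-1-yl}oxirane (oxirane epimers) | CC(C)(C)[Si](C)(C)OCC(=C)[C@@H](C)CCC1OC1(C)C | intermediate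
7 | (4S)-4-methyl-5-[(TBSO)methyl]hex-5-enal | CC(C)(C)[Si](C)(C)OCC(=C)[C@@H](C)CCC=O | intermediate
8 | (5S)-5-methyl-6-[(TBSO)methyl]hept-6-en-2-ol (C2 epimers) | CC(C)(C)[Si](C)(C)OCC(=C)[C@@H](C)CCC(C)O | intermediate
9 | (5S)-5-methyl-6-[(TBSO)methyl]hept-6-en-2-one | CC(C)(C)[Si](C)(C)OCC(=C)[C@@H](C)CCC(C)=O | intermediate
10 | (5S)-2,5-dimethyl-6-[(TBSO)methyl]hept-6-enenitrile (C2 epimers) | CC(C)(C)[Si](C)(C)OCC(=C)[C@@H](C)CCC(C)C#N | intermediate
11 | (5S)-2,5-dimethyl-6-[(TBSO)methyl]hept-6-enal (C2 epimers) | CC(C)(C)[Si](C)(C)OCC(=C)[C@@H](C)CCC(C)C=O | intermediate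
12 | methyl vinyl ketone (but-3-en-2-one) | CC(=O)C=C | starting material
13 | (5S)-2,5-dimethyl-2-(3-oxobutyl)-6-[(TBSO)methyl]hept-6-enal (C2 epimers) | CC(C)(C)[Si](C)(C)OCC(=C)[C@@H](C)CCC(C)(C=O)CCC(C)=O | intermediate
14 | 3-hydroxy-4-methyl-4-{(3S)-3-methyl-4-[(TBSO)methyl]pent-4-en-1-yl}cyclohexan-1-one (diastereomer mixture) | CC(C)(C)[Si](C)(C)OCC(=C)[C@@H](C)CCC1(C)CCC(=O)CC1O | intermediate
15 | 4-methyl-4-{(3S)-3-methyl-4-[(TBSO)methyl]pent-4-en-1-yl}cyclohex-2-en-1-one (C4 epimers) | CC(C)(C)[Si](C)(C)OCC(=C)[C@@H](C)CCC1(C)CCC(=O)C=C1 | intermediate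
16 | trimethyl[(4-methyl-4-{(3S)-3-methyl-4-[(TBSO)methyl]pent-4-en-1-yl}cyclohexa-1,5-dien-1-yl)oxy]silane (C4 epimers) | CC(C)(C)[Si](C)(C)OCC(=C)[C@@H](C)CCC1(C)CC=C(O[Si](C)(C)C)C=C1 | intermediate
17 | 4-methyl-4-{(3S)-3-methyl-4-[(TBSO)methyl]pent-4-en-1-yl}cyclohexa-2,5-dien-1-one | CC(C)(C)[Si](C)(C)OCC(=C)[C@@H](C)CCC1(C)C=CC(=O)C=C1 | intermediate
18 | (4aS,7S,8R,8aR)-4a,7,8-trimethyl-8-[(TBSO)methyl]-4a,5,6,7,8,8a-hexahydronaphthalen-2(1H)-one (cis-fused) | CC(C)(C)[Si](C)(C)OC[C@]1(C)[C@@H](C)CC[C@@]2(C)C=CC(=O)C[C@@H]12 | intermediate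
19 | trimethyl({(4aS,7S,8R,8aR)-4,4a,7,8-tetramethyl-8-[(TBSO)methyl]-1,4,4a,5,6,7,8,8a-octahydronaphthalen-2-yl}oxy)silane (C4 epimer not assigned) | CC(C)(C)[Si](C)(C)OC[C@]1(C)[C@@H](C)CC[C@@]2(C)C(C)C=C(O[Si](C)(C)C)C[C@@H]12 | intermediate
20 | (4aR,7S,8R,8aR)-4,4a,7,8-tetramethyl-8-[(TBSO)methyl]-4a,5,6,7,8,8a-hexahydronaphthalen-2(1H)-one | CC(C)(C)[Si](C)(C)OC[C@]1(C)[C@@H](C)CC[C@@]2(C)C(C)=CC(=O)C[C@@H]12 | intermediate
21 | tert-butyldimethyl{[(4'aR,7'S,8'R,8'aR)-4',4'a,7',8'-tetramethyl-4'a,5',6',7',8',8'a-hexahydro-1'H-spiro[1,3-dithiolane-2,2'-naphthalen]-8'-yl]methoxy}silane | CC(C)(C)[Si](C)(C)OC[C@]1(C)[C@@H](C)CC[C@@]2(C)C(C)=CC3(SCCS3)C[C@@H]12 | intermediate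
22 | [(4'aR,7'S,8'R,8'aR)-4',4'a,7',8'-tetramethyl-4'a,5',6',7',8',8'a-hexahydro-1'H-spiro[1,3-dithiolane-2,2'-naphthalen]-8'-yl]methanol | OC[C@]1(C)[C@@H](C)CC[C@@]2(C)C(C)=CC3(SCCS3)C[C@@H]12 | intermediate
23 | [(1R,2S,4aR,8aR)-1,2,4a,5-tetramethyl-1,2,3,4,4a,7,8,8a-octahydronaphthalen-1-yl]methanol | OC[C@]1(C)[C@@H](C)CC[C@@]2(C)C(C)=CCC[C@@H]12 | intermediate
24 | (1R,2S,4aR,8aR)-1,2,4a,5-tetramethyl-1,2,3,4,4a,7,8,8a-octahydronaphthalene-1-carbaldehyde | O=C[C@]1(C)[C@@H](C)CC[C@@]2(C)C(C)=CCC[C@@H]12 | intermediate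
25 | 4-methoxybenzene-1,3-diol | COc1ccc(O)cc1O | starting material
26 | 1-methoxy-2,4-bis(methoxymethoxy)benzene | COCOc1ccc(OC)c(OCOC)c1 | intermediate
27 | [3-methoxy-2,6-bis(methoxymethoxy)phenyl]lithium | [Li]c1c(OCOC)ccc(OC)c1OCOC | intermediate
28 | [3-methoxy-2,6-bis(methoxymethoxy)phenyl][(1R,2S,4aR,8aR)-1,2,4a,5-tetramethyl-1,2,3,4,4a,7,8,8a-octahydronaphthalen-1-yl]methanol (carbinol epimers) | COCOc1ccc(OC)c(OCOC)c1C(O)[C@]1(C)[C@@H](C)CC[C@@]2(C)C(C)=CCC[C@@H]12 | intermediate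
29 | sodium O-{[3-methoxy-2,6-bis(methoxymethoxy)phenyl][(1R,2S,4aR,8aR)-1,2,4a,5-tetramethyl-1,2,3,4,4a,7,8,8a-octahydronaphthalen-1-yl]methyl} carbonodithioate | COCOc1ccc(OC)c(OCOC)c1C(OC(=S)[S-])[C@]1(C)[C@@H](C)CC[C@@]2(C)C(C)=CCC[C@@H]12.[Na+] | intermediate
30 | O-{[3-methoxy-2,6-bis(methoxymethoxy)phenyl][(1R,2S,4aR,8aR)-1,2,4a,5-tetramethyl-1,2,3,4,4a,7,8,8a-octahydronaphthalen-1-yl]methyl} S-methyl carbonodithioate | COCOc1ccc(OC)c(OCOC)c1C(OC(=S)SC)[C@]1(C)[C@@H](C)CC[C@@]2(C)C(C)=CCC[C@@H]12 | intermediate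
31 | 1-methoxy-2,4-bis(methoxymethoxy)-3-{[(1R,2S,4aR,8aS)-1,2,4a,5-tetramethyl-1,2,3,4,4a,7,8,8a-octahydronaphthalen-1-yl]methyl}benzene | COCOc1ccc(OC)c(OCOC)c1C[C@]1(C)[C@@H](C)CC[C@@]2(C)C(C)=CCC[C@@H]12 | intermediate
32 | 1-methoxy-2,4-bis(methoxymethoxy)-5-nitro-3-{[(1R,2S,4aR,8aS)-1,2,4a,5-tetramethyl-1,2,3,4,4a,7,8,8a-octahydronaphthalen-1-yl]methyl}benzene | COCOc1c([N+](=O)[O-])cc(OC)c(OCOC)c1C[C@]1(C)[C@@H](C)CC[C@@]2(C)C(C)=CCC[C@@H]12 | intermediate
33 | 5-methoxy-2,4-bis(methoxymethoxy)-3-{[(1R,2S,4aR,8aS)-1,2,4a,5-tetramethyl-1,2,3,4,4a,7,8,8a-octahydronaphthalen-1-yl]methyl}aniline | COCOc1c(N)cc(OC)c(OCOC)c1C[C@]1(C)[C@@H](C)CC[C@@]2(C)C(C)=CCC[C@@H]12 | intermediate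
34 | 4-amino-6-methoxy-2-{[(1R,2S,4aR,8aS)-1,2,4a,5-tetramethyl-1,2,3,4,4a,7,8,8a-octahydronaphthalen-1-yl]methyl}benzene-1,3-diol hydrochloride | Nc1cc(OC)c(O)c(C[C@]2(C)[C@@H](C)CC[C@@]3(C)C(C)=CCC[C@@H]23)c1O.Cl | intermediate
35 | 5-methoxy-2-methyl-7-{[(1R,2S,4aR,8aS)-1,2,4a,5-tetramethyl-1,2,3,4,4a,7,8,8a-octahydronaphthalen-1-yl]methyl}-1,3-benzoxazol-6-ol | COc1cc2nc(C)oc2c(C[C@]2(C)[C@@H](C)CC[C@@]3(C)C(C)=CCC[C@@H]23)c1O | target

**Step count**

Total: 22 steps. Longest linear sequence: 21 steps (steps 1–15 and 17–22); step 16 prepares the arene.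

**Steps most likely to fail**

Step 11. The planar C9 radical may discriminate poorly between placing CH3 or CH2OTBS in the axial site of the chair, and to a lesser degree between the two enone arms, so ring B could close to a mixture of C9 and C5 epimers. The fallback moves the stereocontrol to a much larger ether and changes the protecting-group plan to match. Setting out from 17, TBAF in THF should give the dienone alcohol 4-[(3S)-4-(hydroxymethyl)-3-methylpent-4-en-1-yl]-4-methylcyclohexa-2,5-dien-1-one F1. TrCl/Et3N/DMAP should then give the trityl ether 4-methyl-4-{(3S)-3-methyl-4-[(trityloxy)methyl]pent-4-en-1-yl}cyclohexa-2,5-dien-1-one F2, whose CH2OCPh3 arm cannot sit axial beside the spectator enone arm. The same iron-hydride closure should give (4aS,7S,8R,8aR)-4a,7,8-trimethyl-8-[(trityloxy)methyl]-4a,5,6,7,8,8a-hexahydronaphthalen-2(1H)-one F3. Cuprate addition and Saegusa–Ito oxidation as in step 12 should give (4aR,7S,8R,8aR)-4,4a,7,8-tetramethyl-8-[(trityloxy)methyl]-4a,5,6,7,8,8a-hexahydronaphthalen-2(1H)-one F4. The acidic thioketalisation of step 13 cleaves the trityl ether while it forms the dithiolane, and the route is rejoined at 22.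

Step 20. Nitric acid may oxidise the trialkoxyarene (ipso attack, loss of a MOM or methyl group, quinone formation) or add nitrogen oxides to the C3=C4 alkene instead of giving clean substitution. The fallback brings in nitrogen through a carbanion and not an electrophile. Setting out from 31, directed ortho-lithiation (s-BuLi, TMEDA, THF, −78 °C) at the free position ortho to OMOM and trapping with tosyl azide should give 1-azido-5-methoxy-2,4-bis(methoxymethoxy)-3-{[(1R,2S,4aR,8aS)-1,2,4a,5-tetramethyl-1,2,3,4,4a,7,8,8a-octahydronaphthalen-1-yl]methyl}benzene F5. Staudinger reduction (PPh3, THF/H2O) then rejoins the route at 33.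

Step 14. On nickel the allylic C–S cleavage may let the double bond migrate to C2=C3, or the alkene may be partly hydrogenated. The fallback removes the C2 oxygen by hydride substitution and avoids sulfur. Setting out from 20, Luche reduction should give (4aR,7S,8R,8aR)-4,4a,7,8-tetramethyl-8-[(TBSO)methyl]-1,2,4a,5,6,7,8,8a-octahydronaphthalen-2-ol (C2 epimers) F6. Ac2O/pyridine/DMAP should give its acetate (4aR,7S,8R,8aR)-4,4a,7,8-tetramethyl-8-[(TBSO)methyl]-1,2,4a,5,6,7,8,8a-octahydronaphthalen-2-yl acetate F7. Pd(PPh3)4/LiBHEt3 should deliver hydride to the less hindered C2 terminus of the π-allyl complex and give tert-butyldimethyl{[(1R,2S,4aR,8aR)-1,2,4a,5-tetramethyl-1,2,3,4,4a,7,8,8a-octahydronaphthalen-1-yl]methoxy}silane F8. TBAF then rejoins the route at 23.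

**Further compounds**

F1 | step 11 | 4-[(3S)-4-(hydroxymethyl)-3-methylpent-4-en-1-yl]-4-methylcyclohexa-2,5-dien-1-one | OCC(=C)[C@@H](C)CCC1(C)C=CC(=O)C=C1
F2 | step 11 | 4-methyl-4-{(3S)-3-methyl-4-[(trityloxy)methyl]pent-4-en-1-yl}cyclohexa-2,5-dien-1-one | C=C(COC(c1ccccc1)(c1ccccc1)c1ccccc1)[C@@H](C)CCC1(C)C=CC(=O)C=C1
F3 | step 11 | (4aS,7S,8R,8aR)-4a,7,8-trimethyl-8-[(trityloxy)methyl]-4a,5,6,7,8,8a-hexahydronaphthalen-2(1H)-one | O(C[C@]1(C)[C@@H](C)CC[C@@]2(C)C=CC(=O)C[C@@H]12)C(c1ccccc1)(c1ccccc1)c1ccccc1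
F4 | step 11 | (4aR,7S,8R,8aR)-4,4a,7,8-tetramethyl-8-[(trityloxy)methyl]-4a,5,6,7,8,8a-hexahydronaphthalen-2(1H)-one | O(C[C@]1(C)[C@@H](C)CC[C@@]2(C)C(C)=CC(=O)C[C@@H]12)C(c1ccccc1)(c1ccccc1)c1ccccc1
F5 | step 20 | 1-azido-5-methoxy-2,4-bis(methoxymethoxy)-3-{[(1R,2S,4aR,8aS)-1,2,4a,5-tetramethyl-1,2,3,4,4a,7,8,8a-octahydronaphthalen-1-yl]methyl}benzene | COCOc1c(N=[N+]=[N-])cc(OC)c(OCOC)c1C[C@]1(C)[C@@H](C)CC[C@@]2(C)C(C)=CCC[C@@H]12
F6 | step 14 | (4aR,7S,8R,8aR)-4,4a,7,8-tetramethyl-8-[(TBSO)methyl]-1,2,4a,5,6,7,8,8a-octahydronaphthalen-2-ol (C2 epimers) | CC(C)(C)[Si](C)(C)OC[C@]1(C)[C@@H](C)CC[C@@]2(C)C(C)=CC(O)C[C@@H]12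
F7 | step 14 | (4aR,7S,8R,8aR)-4,4a,7,8-tetramethyl-8-[(TBSO)methyl]-1,2,4a,5,6,7,8,8a-octahydronaphthalen-2-yl acetate (C2 epimers) | CC(C)(C)[Si](C)(C)OC[C@]1(C)[C@@H](C)CC[C@@]2(C)C(C)=CC(OC(C)=O)C[C@@H]12
F8 | step 14 | tert-butyldimethyl{[(1R,2S,4aR,8aR)-1,2,4a,5-tetramethyl-1,2,3,4,4a,7,8,8a-octahydronaphthalen-1-yl]methoxy}silane | CC(C)(C)[Si](C)(C)OC[C@]1(C)[C@@H](C)CC[C@@]2(C)C(C)=CCC[C@@H]12
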